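**Plan**

1. Retrosynthesis (labdane numbering): cut C12–C13 (side chain), the C19–O acyl bond (angelate) and C4–C18. Then, with a helper ketone placed at C1, cut the decalin at C5–C10 and C3–C4 to reach an acyclic vinyl ketone–enoate, itself cut at C9–C10 and C8–C9.
2. Forward: a (Z)-iodoalkene holding C4–C8 and C19 is joined to a C9/C11/C12 allylic alcohol. A propanoate Ireland–Claisen rearrangement then brings C10, C20 and C1 and sets C9, and a vinyl ketone supplies C2 and C3.
3. Key event: a silyl-triflate-mediated intramolecular double Michael reaction. C10 adds to C5 and closes ring B, then C4 adds to C3 and closes ring A.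
4. Enabling feature: C10 is a methyl-bearing quaternary carbon next to C1, so a C1 ketone makes it an enol donor. C5 lies β to the carboxyl-level C19 through C4, so a C4=C5 enoate makes it an acceptor. The cis C7=C8 bond of ring B sits in the four-atom chain between them, and C3 ends up β to the C1 carbonyl.
5. Stereochemistry: C9 comes from the ligand-controlled Claisen step. C10 and C5 follow from C9 through 1,3-allylic strain in a chair transition state (trans ring fusion). C4 is set by methylation of the C19 ester enolate anti to the axial C20 methyl. The 13Z and angelate geometries are bought in with (2Z)-3-iodobut-2-enoic acid and angelic acid.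
6. The C1 ketone helper is removed by tosylhydrazone reduction; the C9 vinyl group is the latent C11–C12 unit.

Key step: step 8

Remark: labdane numbers are used throughout (C1–C10 decalin, C11–C16 side chain, C17 on C8, C18 the 4α-methyl, C19 the 4β-CH2O carbon, C20 on C10).
Assumption: the (4S,5S)-diazaborolidine is written in step 6; if its facial preference on this ester is the opposite of the one needed for the (3R) acid 10, its (4R,5R) enantiomer is used instead.

**Step 1**
Reactants: 1 3-[(tert-butyldimethylsilyl)oxy]propanal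
Product: 2 tert-butyl{[(3Z)-4-iodopent-3-en-1-yl]oxy}dimethylsilane
Conditions: EtPPh3I, n-BuLi, THF, 0 °C → rt; I2, −78 °C; NaN(SiMe3)2, −20 °C; then 1, −78 → −20 °C
Reagents that add atoms: (1-iodoethylidene)triphenylphosphorane (generated from ethyltriphenylphosphonium iodide), CC(I)=P(c1ccccc1)(c1ccccc1)c1ccccc1
Why: Stork–Zhao-type Wittig olefination with the α-iodo ylide: the non-stabilised ylide should deliver mainly the (Z)-iodoalkene, i.e. iodine cis to the chain, which is the C7=C8 geometry that ring B needs.

**Step 2**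
Reactants: 2 tert-butyl{[(3Z)-4-iodopent-3-en-1-yl]oxy}dimethylsilane
Product: 3 (3Z)-4-iodopent-3-en-1-ol
Conditions: Bu4NF, THF, 0 °C
Reagents that add atoms: none
Why: Fluoride-mediated silyl ether cleavage is selective for the Si–O bond and leaves the alkenyl iodide untouched.

**Step 3**
Reactants: 3 (3Z)-4-iodopent-3-en-1-ol
Product: 5 methyl (2E,5Z)-6-iodohepta-2,5-dienoate, via iodopentenal 4 (not isolated)
Conditions: Dess–Martin periodinane, NaHCO3, CH2Cl2, 0 °C; then Ph3P=CHCO2Me, rt, one pot
Reagents that add atoms: methyl (triphenylphosphoranylidene)acetate, COC(=O)C=P(c1ccccc1)(c1ccccc1)c1ccccc1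
Why: Dess–Martin oxidation followed at once by Wittig olefination with a stabilised ylide traps the β,γ-unsaturated aldehyde before the C7=C8 bond can move into conjugation and should give the (E)-enoate, the later C4=C5 acceptor.

**Step 4**
Reactants: 5 methyl (2E,5Z)-6-iodohepta-2,5-dienoate; 6 (2E)-3-(tributylstannyl)prop-2-en-1-ol
Product: 7 methyl (2E,5Z,7E)-9-hydroxy-6-methylnona-2,5,7-trienoate
Conditions: PdCl2(MeCN)2 (cat.), DMF, rt, dark
Reagents that add atoms: none
Why: Stille coupling of an alkenyl iodide with an alkenylstannane proceeds with retention at both partners, so the (5Z,7E)-diene arises with the free allylic alcohol and the enoate untouched.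

**Step 5**
Reactants: 7 methyl (2E,5Z,7E)-9-hydroxy-6-methylnona-2,5,7-trienoate
Product: 8 methyl (2E,5Z,7E)-6-methyl-9-(propanoyloxy)nona-2,5,7-trienoate
Conditions: (EtCO)2O, Et3N, DMAP (cat.), CH2Cl2, 0 °C
Reagents that add atoms: propanoic anhydride, CCC(=O)OC(=O)CC
Why: DMAP-catalysed acylation of the primary allylic alcohol installs the propanoate that carries the future C20, C10 and C1.

**Step 6**
Reactants: 8 methyl (2E,5Z,7E)-6-methyl-9-(propanoyloxy)nona-2,5,7-trienoate
Product: 10 (3R,4Z,7E)-3-ethenyl-9-methoxy-2,4-dimethyl-9-oxonona-4,7-dienoic acid (both C2 epimers), via boron ketene acetal 9 (not isolated)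
Conditions: (4S,5S)-2-bromo-1,3-bis{[3,5-bis(trifluoromethyl)phenyl]sulfonyl}-4,5-diphenyl-1,3,2-diazaborolidine, iPr2NEt, CH2Cl2, −78 °C, then −20 °C; aqueous work-up
Reagents that add atoms: none
Why: Enantioselective Ireland–Claisen rearrangement of a boron ketene acetal: the chair [3,3] shift across the (E)-C9=C11 bond forms C9–C10 and the C9 stereocentre (R) on the enolate face left open by the C2-symmetric sulfonamide ligand, amine-mediated enolisation spares the doubly allylic C6–H, and the C10 configuration is of no consequence because it is erased in step 8.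

**Step 7**
Reactants: 10 (3R,4Z,7E)-3-ethenyl-9-methoxy-2,4-dimethyl-9-oxonona-4,7-dienoic acid
Product: 12 methyl (2E,5Z,7R)-7-ethenyl-6,8-dimethyl-9-oxoundeca-2,5,10-trienoate (both C8 epimers), via acid chloride 11 (not isolated)
Conditions: 1-chloro-N,N,2-trimethylprop-1-en-1-amine, CH2Cl2, 0 °C → rt; then Bu3SnCH=CH2, Pd(PPh3)4 (cat.), THF, 50 °C
Reagents that add atoms: tributyl(vinyl)stannane, C=C[Sn](CCCC)(CCCC)CCCC
Why: Neutral acid chloride formation and Stille acylation with the vinylstannane give the vinyl ketone without base or a hard carbon nucleophile, so the enoate, the skipped diene and C9 stay intact.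

**Step 8**
Reactants: 12 methyl (2E,5Z,7R)-7-ethenyl-6,8-dimethyl-9-oxoundeca-2,5,10-trienoate
Product: 16 methyl 1-oxo-13,14,15,16,18-pentanorlabda-7,11-dien-19-oate (trans-decalone ester; C4 epimers), via silyloxydiene 13 (not isolated), via silyl ketene acetal 14 (not isolated), via silyl enol ether 15 (not isolated)
Conditions: TBSOTf, iPr2NEt, CH2Cl2, −78 → 0 °C; then 1 M HCl, THF, 0 °C
Reagents that add atoms: none
Why: The hindered amine and silyl triflate enolise the ketone toward C10, the only enolisable side, to give silyloxydiene 13; silyl-triflate activation of the enoate then lets C10 add to C5 (Mukaiyama–Michael), the silyl ketene acetal 14 so formed adds through C4 to C3 of the regenerated vinyl ketone, and acid hydrolysis of enol ether 15 gives 16. The closest known reaction type is the intramolecular double Michael reaction of enone–enoates, a stepwise formal [4+2] cycloaddition of a 2-oxydiene. Ring B closes 6-exo-trig through C5–C10, the cis C7=C8 bond being part of the four-atom chain, and ring A closes 6-endo-trig through C3–C4. C10 and C5 are controlled by C9: in the chair-like transition state the C9–H bond eclipses the C10=C1 enol ether to minimise 1,3-allylic strain and the vinyl group lies anti to the incoming C5, so the C1 arm becomes equatorial and the C20 methyl axial and cis to C11, while the enoate arm takes the equatorial site and places H5 trans to C20. The two equatorial arms can then only close to the trans-fused decalin, and C4 is formed without control because it is reset in step 11. The step needs chemoselectivity for ketone enolisation over deprotonation at the doubly allylic C6 and over amine addition to the vinyl ketone, which the soft silyl triflate and hindered amine conditions secure, and 6-exo rather than 8-endo attack on the enoate, which the chain length secures.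

**Step 9**
Reactants: 16 methyl 1-oxo-13,14,15,16,18-pentanorlabda-7,11-dien-19-oate
Product: 17 C1 tosylhydrazone of 16
Conditions: TsNHNH2, AcOH (cat.), EtOH, 60 °C
Reagents that add atoms: 4-methylbenzenesulfonohydrazide, Cc1ccc(cc1)S(=O)(=O)NN
Why: Acid-catalysed condensation of the only ketone with tosylhydrazide gives the tosylhydrazone, the handle for removing the C1 helper oxygen.

**Step 10**
Reactants: 17 C1 tosylhydrazone of 16
Product: 18 methyl 13,14,15,16,18-pentanorlabda-7,11-dien-19-oate (C4 epimers)
Conditions: catecholborane, CHCl3, 0 °C → rt; then NaOAc·3H2O, reflux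
Reagents that add atoms: none
Why: Reduction of the tosylhydrazone with catecholborane (mild variant of the Caglioti reaction): hydride addition to C=N and acetate-induced loss of sulfinate and dinitrogen leave C1 as CH2 without touching the ester or the alkenes.

**Step 11**
Reactants: 18 methyl 13,14,15,16,18-pentanorlabda-7,11-dien-19-oate
Product: 19 methyl 13,14,15,16-tetranorlabda-7,11-dien-19-oate (4S; 4α-methyl and 4β-ester)
Conditions: LiN(iPr)2, THF, −78 → 0 °C; MeI, DMPU, −78 °C → rt
Reagents that add atoms: iodomethane, CI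
Why: Ester enolate alkylation: methyl iodide should approach the planar C4 enolate from the equatorial α face, anti to the axial C20 methyl, which gives the 4α-methyl 4β-ester (4S) and merges both C4 epimers.

**Step 12**
Reactants: 19 methyl 13,14,15,16-tetranorlabda-7,11-dien-19-oate
Product: 20 13,14,15,16-tetranorlabda-7,11-dien-19-ol
Conditions: LiAlH4, THF, reflux
Reagents that add atoms: none
Why: Hydride reduction of the hindered axial ester gives the neopentyl C19 alcohol; the isolated alkenes are inert.

**Step 13**
Reactants: 20 13,14,15,16-tetranorlabda-7,11-dien-19-ol; 21 angelic acid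
Product: 22 13,14,15,16-tetranorlabda-7,11-dien-19-yl (2Z)-2-methylbut-2-enoate
Conditions: 2,4,6-trichlorobenzoyl chloride, Et3N, toluene, rt; then 20, 80 °C, no DMAP
Reagents that add atoms: none
Why: Yamaguchi mixed-anhydride esterification run without a nucleophilic catalyst acylates the hindered primary alcohol while avoiding the addition–elimination pathway that would turn the angelate into the tiglate.

**Step 14**
Reactants: 22 13,14,15,16-tetranorlabda-7,11-dien-19-yl (2Z)-2-methylbut-2-enoate; 23 (2Z)-3-iodobut-2-enoic acid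
Product: 25 (4S,5R,9S,10R,13Z)-19-{[(2Z)-2-methylbut-2-enoyl]oxy}labda-7,13-dien-15-oic acid, via alkylborane 24 (not isolated)
Conditions: 9-BBN, THF, rt → 40 °C; then 23, PdCl2(dppf) (cat.), AsPh3, Cs2CO3, DMF–H2O, rt; dilute citric acid work-up
Reagents that add atoms: none
Why: Anti-Markovnikov hydroboration of the only monosubstituted alkene followed by B-alkyl Suzuki–Miyaura coupling, which retains the geometry of the (Z)-iodoalkene, places C12 cis to the carboxyl group and so gives the (13Z) acid directly; the mild carbonate base leaves the angelate intact.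

**Compound list**

1 | 3-[(tert-butyldimethylsilyl)oxy]propanal | O=CCCO[Si](C)(C)C(C)(C)C | starting material
2 | tert-butyl{[(3Z)-4-iodopent-3-en-1-yl]oxy}dimethylsilane | I/C(C)=C\CCO[Si](C)(C)C(C)(C)C | intermediate
3 | (3Z)-4-iodopent-3-en-1-ol | I/C(C)=C\CCO | intermediate
4 | (3Z)-4-iodopent-3-enal | I/C(C)=C\CC=O | intermediate
5 | methyl (2E,5Z)-6-iodohepta-2,5-dienoate | I/C(C)=C\C/C=C/C(=O)OC | intermediate
6 | (2E)-3-(tributylstannyl)prop-2-en-1-ol | OC/C=C/[Sn](CCCC)(CCCC)CCCC | starting material
7 | methyl (2E,5Z,7E)-9-hydroxy-6-methylnona-2,5,7-trienoate | OC/C=C/C(C)=C\C/C=C/C(=O)OC | intermediate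
8 | methyl (2E,5Z,7E)-6-methyl-9-(propanoyloxy)nona-2,5,7-trienoate | CCC(=O)OC/C=C/C(C)=C\C/C=C/C(=O)OC | intermediate
9 | boron ketene acetal of 8 (O-boryl enolate carrying the (4S,5S)-diazaborolidine; enolate geometry open) | CC=C(OC/C=C/C(C)=C\C/C=C/C(=O)OC)OB1N(S(=O)(=O)c2cc(cc(c2)C(F)(F)F)C(F)(F)F)[C@@H](c2ccccc2)[C@H](c2ccccc2)N1S(=O)(=O)c1cc(cc(c1)C(F)(F)F)C(F)(F)F | intermediate
10 | (3R,4Z,7E)-3-ethenyl-9-methoxy-2,4-dimethyl-9-oxonona-4,7-dienoic acid (both C2 epimers) | OC(=O)C(C)[C@@H](C=C)/C(C)=C\C/C=C/C(=O)OC | intermediate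
11 | acid chloride of 10 | ClC(=O)C(C)[C@@H](C=C)/C(C)=C\C/C=C/C(=O)OC | intermediate
12 | methyl (2E,5Z,7R)-7-ethenyl-6,8-dimethyl-9-oxoundeca-2,5,10-trienoate (both C8 epimers) | C=CC(=O)C(C)[C@@H](C=C)/C(C)=C\C/C=C/C(=O)OC | intermediate
13 | tert-butyldimethylsilyl dienol ether of 12 (2-silyloxydiene, C10=C1 geometry open, C9 as in 12) | C=CC(O[Si](C)(C)C(C)(C)C)=C(C)[C@@H](C=C)/C(C)=C\C/C=C/C(=O)OC | intermediate
14 | ring B closed silyl ketene acetal: cyclohexene with C10 carrying methyl (β) and acryloyl, C9 vinyl (β), C5 carrying the CH=C(OMe)OTBS arm (H5 α) | C=CC(=O)[C@]1(C)[C@@H](C=C)C(C)=CC[C@H]1C=C(OC)O[Si](C)(C)C(C)(C)C | intermediate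
15 | methyl 1-[(tert-butyldimethylsilyl)oxy]-13,14,15,16,18-pentanorlabda-1,7,11-trien-19-oate (C4 epimers) | COC(=O)C1CC=C(O[Si](C)(C)C(C)(C)C)[C@]2(C)[C@@H](C=C)C(C)=CC[C@@H]12 | intermediate
16 | methyl 1-oxo-13,14,15,16,18-pentanorlabda-7,11-dien-19-oate (5α-H, 9α-H, 10β-methyl; C4 epimers) | COC(=O)C1CCC(=O)[C@]2(C)[C@@H](C=C)C(C)=CC[C@@H]12 | intermediate
17 | C1 tosylhydrazone of 16 | COC(=O)C1CCC(=NNS(=O)(=O)c3ccc(C)cc3)[C@]2(C)[C@@H](C=C)C(C)=CC[C@@H]12 | intermediate
18 | methyl 13,14,15,16,18-pentanorlabda-7,11-dien-19-oate (C4 epimers) | COC(=O)C1CCC[C@]2(C)[C@@H](C=C)C(C)=CC[C@@H]12 | intermediate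
19 | methyl 13,14,15,16-tetranorlabda-7,11-dien-19-oate (4S; 4α-methyl, 4β-ester) | COC(=O)[C@@]1(C)CCC[C@]2(C)[C@@H](C=C)C(C)=CC[C@@H]12 | intermediate
20 | 13,14,15,16-tetranorlabda-7,11-dien-19-ol | OC[C@@]1(C)CCC[C@]2(C)[C@@H](C=C)C(C)=CC[C@@H]12 | intermediate
21 | angelic acid, (2Z)-2-methylbut-2-enoic acid | C/C=C(/C)C(=O)O | starting material
22 | 13,14,15,16-tetranorlabda-7,11-dien-19-yl (2Z)-2-methylbut-2-enoate | C/C=C(/C)C(=O)OC[C@@]1(C)CCC[C@]2(C)[C@@H](C=C)C(C)=CC[C@@H]12 | intermediate
23 | (2Z)-3-iodobut-2-enoic acid | I/C(C)=C\C(=O)O | starting material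
24 | 12-(9-borabicyclo[3.3.1]nonan-9-yl)-13,14,15,16-tetranorlabd-7-en-19-yl (2Z)-2-methylbut-2-enoate | C/C=C(/C)C(=O)OC[C@@]1(C)CCC[C@]2(C)[C@@H](CCB3C4CCCC3CCC4)C(C)=CC[C@@H]12 | intermediate
25 | (4S,5R,9S,10R,13Z)-19-{[(2Z)-2-methylbut-2-enoyl]oxy}labda-7,13-dien-15-oic acid | C/C=C(/C)C(=O)OC[C@@]1(C)CCC[C@]2(C)[C@@H](CC/C(C)=C\C(=O)O)C(C)=CC[C@@H]12 | target

**Step count**

Total step count: 14. Longest linear sequence: 14 steps (1 to 25); compounds 6, 21 and 23 are bought.

**Steps most likely to fail**

Step 8. The addition of the fully substituted C10 enol carbon to the unactivated enoate may be slower than oligomerisation of the vinyl ketone or loss of the silyl group under the Lewis-acidic conditions. Facial control by C9 may also be incomplete. The fallback sets out from 12 and returns at 16. Compound 12 is converted with iPr3SiOTf and iPr2NEt into the isolable triisopropylsilyl dienol ether F1. This is heated in toluene (about 140 °C, sealed tube, radical inhibitor), so that C5–C10 and C3–C4 form in a neutral, concerted thermal intramolecular Diels–Alder reaction instead of two ionic conjugate additions. The product is the bicyclic triisopropylsilyl enol ether F2, which Bu4NF buffered with AcOH cleaves to 16.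

Step 6. The chiral boron ligand may not discriminate the enolate faces well enough on this dienyl ester, or enolisation may compete at the doubly allylic C6 position. The fallback sets out from 7 and returns at 10. Compound 7 is turned into the dienyl methyl carbonate F3 (ClCO2Me, pyridine). An iridium-catalysed, branch-selective asymmetric allylic alkylation ([Ir(cod)Cl]2, chiral phosphoramidite ligand) with di-tert-butyl methylmalonate then gives the di-tert-butyl malonate F4, with C9 set by the catalyst. CF3CO2H at 0 °C cleaves both tert-butyl esters to the malonic acid F5, and gentle heating in toluene causes decarboxylation to 10.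

Step 14. The carboxylate of the coupling partner may retard transmetalation, so that protodeboronation of the alkylborane competes. Hydroboration of the hindered vinyl group may also be incomplete. The fallback sets out from 22 and returns at 25. Acid 23 is esterified with 2-(trimethylsilyl)ethanol (carbodiimide coupling) to 2-(trimethylsilyl)ethyl (2Z)-3-iodobut-2-enoate F6. The hydroboration and Suzuki–Miyaura coupling of step 14 are run with this ester and give the 2-(trimethylsilyl)ethyl ester of the target F7. Bu4NF in THF at 0 °C then releases 25 and leaves the angelate in place.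

**Further compounds**

F1 | step 8 | triisopropylsilyl dienol ether of 12 (2-silyloxydiene, C9 as in 12) | C=CC(O[Si](C(C)C)(C(C)C)C(C)C)=C(C)[C@@H](C=C)/C(C)=C\C/C=C/C(=O)OC
F2 | step 8 | methyl 1-[(triisopropylsilyl)oxy]-13,14,15,16,18-pentanorlabda-1,7,11-trien-19-oate (C4 epimers) | COC(=O)C1CC=C(O[Si](C(C)C)(C(C)C)C(C)C)[C@]2(C)[C@@H](C=C)C(C)=CC[C@@H]12
F3 | step 6 | methyl (2E,5Z,7E)-9-[(methoxycarbonyl)oxy]-6-methylnona-2,5,7-trienoate | COC(=O)OC/C=C/C(C)=C\C/C=C/C(=O)OC
F4 | step 6 | di-tert-butyl 2-methyl-2-[(3S,4Z,7E)-9-methoxy-4-methyl-9-oxonona-1,4,7-trien-3-yl]propanedioate | CC(C)(C)OC(=O)C(C)(C(=O)OC(C)(C)C)[C@@H](C=C)/C(C)=C\C/C=C/C(=O)OC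
F5 | step 6 | 2-methyl-2-[(3S,4Z,7E)-9-methoxy-4-methyl-9-oxonona-1,4,7-trien-3-yl]propanedioic acid | OC(=O)C(C)(C(=O)O)[C@@H](C=C)/C(C)=C\C/C=C/C(=O)OC
F6 | step 14 | 2-(trimethylsilyl)ethyl (2Z)-3-iodobut-2-enoate | I/C(C)=C\C(=O)OCC[Si](C)(C)C
F7 | step 14 | 2-(trimethylsilyl)ethyl (4S,5R,9S,10R,13Z)-19-{[(2Z)-2-methylbut-2-enoyl]oxy}labda-7,13-dien-15-oate | C/C=C(/C)C(=O)OC[C@@]1(C)CCC[C@]2(C)[C@@H](CC/C(C)=C\C(=O)OCC[Si](C)(C)C)C(C)=CC[C@@H]12
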